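## Structural features

The target is a flavanone: aromatic ring A is fused through C4a and C8a to the dihydropyranone ring C (O1, C2, C3, C4), and an unsubstituted phenyl ring B sits on C2. Ring A is substituted everywhere except C5: C7 carries a free phenol, and the two carbons flanking it, C6 and C8, each carry a 3-methylbut-2-enyl (prenyl) chain. C2 is the only stereocentre (S); it is benzylic, bonded to O1 and β to the C4 ketone, and no neighbouring stereocentre exists from which its configuration could be relayed. Because the aryloxy group is a β-leaving group of the ketone, base (and more slowly acid) can open ring C to the achiral 2'-hydroxychalcone and reclose it, which erases C2. The other fragile elements are the two trisubstituted alkenes, which cyclise onto the neighbouring phenol under acid and do not tolerate electrophiles or unselective hydrogenation. The real difficulty is to set C2 as one enantiomer and never expose it to a ring-opening pathway, while two prenyl groups are placed on both flanks of the phenol. The plan exploits the fact that O1–C8a is an aryl ether bond lying between C8 and C4a. If that bond is formed last, from a C8a bromide and a C2 carbinol set by ketone reduction, the C2–O bond is never broken, and with C4 held as an alcohol no enolisable ketone is present when the ring closes.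

## Logic of the disconnections

18 to 17. The bond in question is the O–CH2 bond of an acetal on the C7 oxygen. The phenol must be masked through the base, hydride, palladium and oxidation steps. The forward removal has to be mild enough that the prenyl alkenes do not close onto the freed phenol and ring C does not open.

17 to 16. No skeletal bond is cut; the C4 carbonyl is taken back to a carbinol (C4–H and O–H added). This removes the β-aryloxy ketone, and so the retro-oxa-Michael pathway, from the ring-closing step. The forward oxidation must be neutral and selective for the benzylic alcohol over two alkenes.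

16 to 15. The O1–C8a aryl ether bond is cut, which opens ring C to an acyclic 1,3-diol with bromine on C8a. The gain is that the stereocentre now sits in an open chain and its C–O bond is untouched by the closure. The demand is a C–O coupling in which reductive elimination outruns β-hydride elimination and only the hydroxyl that can form a six-membered ring reacts. The diol is kept unprotected, since the two benzylic hydroxyls cannot be told apart cheaply and the C4 hydroxyl has no productive outlet.

15 to 13 (through 14). The two carbinol C–H bonds are removed, tracing both stereocentres to a 1,3-diketone. The forward step must deliver hydride to the benzoyl carbonyl under catalyst control, because that carbinol becomes C2. The other carbinol becomes C4 and is oxidised later, so its configuration is sacrificial.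

13 to 11 and 12. The C–C bond between the central methylene (future C3) and the benzoyl carbon (future C2) is cut. This splits ring B off as 12 and leaves a methyl ketone. The forward step is a crossed Claisen condensation that must tolerate the aryl bromide.

11 to 10. The O–CH2 bond of the acetal is cut, returning the free phenol needed to direct the prenylations.

10 to 7 (through 8 and 9), then to 6 and 2. The aryl C5'–CH2 bond of one prenyl group is cut and traded for the O–C bond of a tertiary allyl ether, which is traced through its alkyne to the phenol and 2. A [3,3] shift can place the chain only ortho to oxygen, which is exactly where it is needed. The forward sequence needs a semihydrogenation that spares the C–Br bond and the existing prenyl alkene.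

6 to 3 (through 4 and 5), then to 1 and 2. The aryl C3'–CH2 bond of the other prenyl group is cut in the same way. Either ortho carbon may be served first, because the second round fills whichever is left.

## Other disconnections considered

Alternative 1: The cut is the C2–C3 bond of ring C. In the forward step the racemic enol acetal A1 would be ionised at its C2–O3 bond by a chiral MeAl(OAr)2, giving an O1=C2 oxocarbenium ion and a C4 aluminium enolate. These would recombine at carbon to close ring C as the silyl-protected flavanone A2.
- In favour: one step forms a skeletal C–C bond, ring C and the stereocentre. It starts from a racemate whose stereocentre is erased on ionisation, and C4 stays at the ketone level, so there is no reduction–oxidation detour. On bond and redox economy it is better than the chosen plan, whose key step makes one C–O bond and no stereocentre.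
- Against: the sense of addition would have to be dictated by the aluminium ligands alone while an ion pair collapses. The cation is planar and only weakly stabilised by an aryl oxygen, so high selectivity has no firm basis. The same Lewis acid can reopen A2 at C2–O1 and erode the selectivity. The cation also sits beside the C8 prenyl alkene, inviting Prins-type capture.
- Comparison: A1 needs the same doubly prenylated ring A plus a carbonyl methylenation, so no prenylation work is saved. On mechanism the chosen plan rests on catalyst-controlled hydride transfer to an aryl ketone and a stereoretentive coupling, both well founded. On step count the alternative would be about two steps shorter if it delivered, and its final buffered desilylation is the equal of the acetal removal used here.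

Alternative 2: The cuts are C5–C6 and C8–C8a, so ring A is built from acyclic pieces. The symmetrical ketone A3 and the malonate A4 would condense under excess NaOEt, by addition–elimination and then Claisen closure with aromatisation, to the resorcylate A5.
- In favour: the symmetry of A3 places both prenyl groups without any regiochemical question and without aromatic prenylation. One step reaches the fully substituted ring A, where the chosen plan spends four. On this point the alternative is clearly better.
- Against: A5 carries hydroxyl, not bromine, on C8a, so the O1–C8a bond already exists. Ring C would then have to close at C2–O or by chalcone cyclisation, the very equilibrium that racemises the target, so the stereochemical problem stays unsolved. The ester must still become the three-carbon ketone chain, the two phenols must be differentiated, and the enolate oxygen can attack the ester to give a pyranone instead of the arene.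
- Comparison: the mechanism is a thermodynamically driven aromatisation against a catalytic coupling; both are sound. Counting the extra steps to reach a ring C precursor and set C2, the alternative is unlikely to be shorter overall, and its stereocontrol is less secure.

Alternative 3: The cuts are C4a–C4, C4–C3 and O1–C2. The iodoresorcinol A6, carbon monoxide A7 and phenylacetylene A8 would combine under PdCl2(PPh3)2 in a secondary amine. The sequence is oxidative addition into C–I, CO insertion, alkynyl coupling to an ynone and 6-endo closure by the phenol oxygen, giving the flavone A9.
- In favour: three bonds and ring C form in one step from simple partners. This is the most convergent route to the skeleton and better in step economy than the chosen plan.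
- Against: A9 is flat, so C2 must be created last by enantioselective 1,4-reduction of a vinylogous ester. That substrate carries an acidic phenol conjugated to the carbonyl and two alkenes that compete under hydrogenation. The flavanone formed is labile under the basic conditions typical of conjugate reductions. Iodination to A6 next to prenyl groups invites iodo-etherification, and 5-exo closure competes with 6-endo.
- Comparison: the ring A demand is the same. The chosen plan sets the stereocentre early on an ordinary aryl ketone and then shields it, whereas this one sets it at the end on the least reactive acceptor. The alternative is shorter only if that last reduction can be made chemo- and enantioselective.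

Key step: step 8

Remark 1: in step 2 the [3,3] shift is expected to go mainly to C3', the ortho carbon next to bromine, as meta electron-withdrawing groups usually steer it there. Any C5' isomer is carried along unseparated, because step 4 fills the remaining ortho carbon and both isomers end as 10.

Remark 2: in step 7 the benzoyl carbonyl, which has no ortho substituent, is taken to be reduced first; this defines intermediate 14.

Remark 3: the descriptors of 15 (1S,3S), 16 (2S,4S) and 18 (2S) were derived from the drawn structures and agree with one another; the CIP order O > aryl > CH2 > H holds at the phenyl-bearing carbon throughout.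

## Route

Step 1
Reactants: 1 2'-bromo-4'-hydroxyacetophenone [1-(2-bromo-4-hydroxyphenyl)ethanone]; 2 3-chloro-3-methylbut-1-yne
Product: 3 1-[2-bromo-4-(2-methylbut-3-yn-2-yloxy)phenyl]ethanone
Conditions: K2CO3, KI, CuI (cat.), acetone, reflux
Reagents that add atoms: none
Why: Copper-assisted O-alkylation of the phenoxide with the tertiary propargylic chloride gives the tertiary aryl propargyl ether; the acidic para-acylphenol is a good partner, and the aryl bromide and ketone are inert to carbonate in acetone.

Step 2
Reactants: 3 1-[2-bromo-4-(2-methylbut-3-yn-2-yloxy)phenyl]ethanone
Product: 6 1-[2-bromo-4-hydroxy-3-(3-methylbut-2-enyl)phenyl]ethanone, via tertiary allyl ether 4 (not isolated), via ortho-dienone 5 (not isolated)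
Conditions: H2 (1 atm), Pd/CaCO3 poisoned with Pb(OAc)2, quinoline, o-xylene, rt; filter; then 130 °C
Reagents that add atoms: none
Why: Lindlar-type semihydrogenation stops at alkene 4 and spares the C–Br bond and the ketone; on heating, 4 undergoes the aromatic Claisen rearrangement ([3,3] shift), which delivers the 1,1-dimethylallyl group transposed as a prenyl group to the ortho carbon, and dienone 5 tautomerises to the phenol. Telescoping avoids isolating the acid-sensitive tertiary ether.

Step 3
Reactants: 6 1-[2-bromo-4-hydroxy-3-(3-methylbut-2-enyl)phenyl]ethanone; 2 3-chloro-3-methylbut-1-yne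
Product: 7 1-[2-bromo-3-(3-methylbut-2-enyl)-4-(2-methylbut-3-yn-2-yloxy)phenyl]ethanone
Conditions: K2CO3, KI, CuI (cat.), acetone, reflux
Reagents that add atoms: none
Why: Same copper-assisted O-alkylation as in step 1; the phenol still has one open flank and the prenyl alkene is inert.

Step 4
Reactants: 7 1-[2-bromo-3-(3-methylbut-2-enyl)-4-(2-methylbut-3-yn-2-yloxy)phenyl]ethanone
Product: 10 1-[2-bromo-4-hydroxy-3,5-bis(3-methylbut-2-enyl)phenyl]ethanone, via tertiary allyl ether 8 (not isolated), via ortho-dienone 9 (not isolated)
Conditions: H2 (1 atm), Pd/CaCO3 poisoned with Pb(OAc)2, quinoline, o-xylene, rt; filter; then 130 °C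
Reagents that add atoms: none
Why: Second semihydrogenation–Claisen sequence; the trisubstituted prenyl alkene is not reduced on the poisoned catalyst. With one ortho carbon occupied and the para carbon bearing the acetyl group, the [3,3] shift has a single productive terminus, so dienone 9 tautomerises to the diprenylphenol.

Step 5
Reactants: 10 1-[2-bromo-4-hydroxy-3,5-bis(3-methylbut-2-enyl)phenyl]ethanone
Product: 11 1-[2-bromo-4-(methoxymethoxy)-3,5-bis(3-methylbut-2-enyl)phenyl]ethanone
Conditions: MOMCl, K2CO3, acetone, 0 °C → rt
Reagents that add atoms: chloromethyl methyl ether, COCCl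
Why: O-alkylation of the acidic para-acylphenoxide with the reactive α-chloro ether gives the MOM acetal, which is stable to the hydride base, the formic acid–amine medium and the carbonate used later.

Step 6
Reactants: 11 1-[2-bromo-4-(methoxymethoxy)-3,5-bis(3-methylbut-2-enyl)phenyl]ethanone; 12 methyl benzoate
Product: 13 1-[2-bromo-4-(methoxymethoxy)-3,5-bis(3-methylbut-2-enyl)phenyl]-3-phenylpropane-1,3-dione
Conditions: NaH, THF, 65 °C; then aq NH4Cl
Reagents that add atoms: none
Why: Crossed Claisen condensation: the sodium enolate of the methyl ketone acylates the non-enolisable ester, and deprotonation of the 1,3-diketone drives the equilibrium. NaH in THF leaves the aryl bromide, the acetal and the prenyl groups alone.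

Step 7
Reactants: 13 1-[2-bromo-4-(methoxymethoxy)-3,5-bis(3-methylbut-2-enyl)phenyl]-3-phenylpropane-1,3-dione
Product: 15 (1S,3S)-1-[2-bromo-4-(methoxymethoxy)-3,5-bis(3-methylbut-2-enyl)phenyl]-3-phenylpropane-1,3-diol, via hydroxy ketone 14 (not isolated)
Conditions: RuCl[(S,S)-TsDPEN](p-cymene) (2 mol%), HCO2H/Et3N (5:2), DMF, 40 °C
Reagents that add atoms: none
Why: Noyori–Ikariya asymmetric transfer hydrogenation: hydride on ruthenium and proton on nitrogen are delivered together to each aryl ketone in an outer-sphere six-membered transition state, with the aryl group held by a CH–π contact to the cymene ligand, so the (S,S) ligand sets S at both carbinols (anti-diol) under catalyst control. The C3 carbinol, the future C2, comes from an unhindered benzoyl group, the best substrate class for this catalyst; the C1 carbinol is oxidised again in step 9, so its configuration is not critical.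

Step 8
Reactants: 15 (1S,3S)-1-[2-bromo-4-(methoxymethoxy)-3,5-bis(3-methylbut-2-enyl)phenyl]-3-phenylpropane-1,3-diol
Product: 16 (2S,4S)-7-(methoxymethoxy)-6,8-bis(3-methylbut-2-enyl)-2-phenylchroman-4-ol
Conditions: Pd(OAc)2 (5 mol%), 2-(di-tert-butylphosphino)-1,1'-binaphthyl (racemic, 6 mol%), Cs2CO3, toluene, 80 °C
Reagents that add atoms: none
Why: Pd(OAc)2 is reduced in the flask to zerovalent palladium bound to the bulky binaphthyl phosphine, which inserts into the C8a–Br bond of 15. Cs2CO3 deprotonates the palladium-bound C3 hydroxyl of the diol (the future O1), giving a seven-membered arylpalladium alkoxide (Pd, C8a, C4a, C4, C3, C2, O) at divalent palladium. C–O reductive elimination then forms O1–C8a and closes the six-membered ring C, formally a 6-exo attack of oxygen on the aryl carbon with release of zerovalent palladium. The closest known reaction type is the palladium-catalysed intramolecular etherification of ortho-haloaryl-substituted secondary alcohols to chromans (Buchwald–Hartwig C–O coupling). No stereocentre is created: neither carbinol C–O bond is broken, so C2 and C4 of 16 keep the S configurations set in step 7. Site selectivity between the two hydroxyls is secured by ring size, since the C1 alkoxide can only form a five-membered chelate whose reductive elimination would give a four-membered ring; reductive elimination over β-hydride elimination is secured by the bulky, electron-rich di-tert-butylphosphine. The prenyl alkenes cannot intercept the arylpalladium species (only 4-exo or 5-endo insertions would be open), and because C4 is an alcohol the carbonate base has no enolate route to reopen the ring. The diol is used unprotected because differentiating its two benzylic hydroxyls would cost steps and the C4 hydroxyl has no productive outlet.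

Step 9
Reactants: 16 (2S,4S)-7-(methoxymethoxy)-6,8-bis(3-methylbut-2-enyl)-2-phenylchroman-4-ol
Product: 17 (2S)-7-(methoxymethoxy)-6,8-bis(3-methylbut-2-enyl)-2-phenylchroman-4-one
Conditions: MnO2 (activated, excess), CH2Cl2, rt
Reagents that add atoms: none
Why: MnO2 oxidises the electron-rich benzylic C4 alcohol (activated by O1 ortho and the C7 oxygen para) under neutral conditions and leaves the prenyl alkenes and the acetal untouched. Without base the β-aryloxy ketone cannot open, so C2 is kept.

Step 10
Reactants: 17 (2S)-7-(methoxymethoxy)-6,8-bis(3-methylbut-2-enyl)-2-phenylchroman-4-one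
Product: 18 (2S)-7-hydroxy-6,8-bis(3-methylbut-2-enyl)-2-phenylchroman-4-one (7-hydroxy-6,8-diprenylflavanone)
Conditions: HCl (ca. 1 M) in MeOH, 0 °C → rt
Reagents that add atoms: none
Why: Acid-catalysed acetal exchange with methanol releases the phenol. Dilute acid at or below room temperature keeps protonation of the prenyl alkenes and acid-mediated opening of ring C slow, so the alkenes and C2 should survive.

## Compound list

1 | 2'-bromo-4'-hydroxyacetophenone [1-(2-bromo-4-hydroxyphenyl)ethanone] | CC(=O)c1ccc(O)cc1Br | starting material
2 | 3-chloro-3-methylbut-1-yne | CC(C)(Cl)C#C | starting material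
3 | 1-[2-bromo-4-(2-methylbut-3-yn-2-yloxy)phenyl]ethanone | CC(=O)c1ccc(OC(C)(C)C#C)cc1Br | intermediate
4 | 1-[2-bromo-4-(2-methylbut-3-en-2-yloxy)phenyl]ethanone | CC(=O)c1ccc(OC(C)(C)C=C)cc1Br | intermediate
5 | 4-acetyl-5-bromo-6-(3-methylbut-2-enyl)cyclohexa-2,4-dien-1-one | CC(=O)C1=C(Br)C(CC=C(C)C)C(=O)C=C1 | intermediate
6 | 1-[2-bromo-4-hydroxy-3-(3-methylbut-2-enyl)phenyl]ethanone | CC(=O)c1ccc(O)c(CC=C(C)C)c1Br | intermediate
7 | 1-[2-bromo-3-(3-methylbut-2-enyl)-4-(2-methylbut-3-yn-2-yloxy)phenyl]ethanone | CC(=O)c1ccc(OC(C)(C)C#C)c(CC=C(C)C)c1Br | intermediate
8 | 1-[2-bromo-3-(3-methylbut-2-enyl)-4-(2-methylbut-3-en-2-yloxy)phenyl]ethanone | CC(=O)c1ccc(OC(C)(C)C=C)c(CC=C(C)C)c1Br | intermediate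
9 | 4-acetyl-3-bromo-2,6-bis(3-methylbut-2-enyl)cyclohexa-2,4-dien-1-one | CC(=O)C1=CC(CC=C(C)C)C(=O)C(CC=C(C)C)=C1Br | intermediate
10 | 1-[2-bromo-4-hydroxy-3,5-bis(3-methylbut-2-enyl)phenyl]ethanone | CC(=O)c1cc(CC=C(C)C)c(O)c(CC=C(C)C)c1Br | intermediate
11 | 1-[2-bromo-4-(methoxymethoxy)-3,5-bis(3-methylbut-2-enyl)phenyl]ethanone | CC(=O)c1cc(CC=C(C)C)c(OCOC)c(CC=C(C)C)c1Br | intermediate
12 | methyl benzoate | COC(=O)c1ccccc1 | starting material
13 | 1-[2-bromo-4-(methoxymethoxy)-3,5-bis(3-methylbut-2-enyl)phenyl]-3-phenylpropane-1,3-dione | O=C(CC(=O)c1ccccc1)c1cc(CC=C(C)C)c(OCOC)c(CC=C(C)C)c1Br | intermediate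
14 | (3S)-1-[2-bromo-4-(methoxymethoxy)-3,5-bis(3-methylbut-2-enyl)phenyl]-3-hydroxy-3-phenylpropan-1-one | O[C@H](c1ccccc1)CC(=O)c1cc(CC=C(C)C)c(OCOC)c(CC=C(C)C)c1Br | intermediate
15 | (1S,3S)-1-[2-bromo-4-(methoxymethoxy)-3,5-bis(3-methylbut-2-enyl)phenyl]-3-phenylpropane-1,3-diol | O[C@H](c1ccccc1)C[C@H](O)c1cc(CC=C(C)C)c(OCOC)c(CC=C(C)C)c1Br | intermediate
16 | (2S,4S)-7-(methoxymethoxy)-6,8-bis(3-methylbut-2-enyl)-2-phenylchroman-4-ol | COCOc1c(CC=C(C)C)cc2c(c1CC=C(C)C)O[C@H](c1ccccc1)C[C@@H]2O | intermediate
17 | (2S)-7-(methoxymethoxy)-6,8-bis(3-methylbut-2-enyl)-2-phenylchroman-4-one | COCOc1c(CC=C(C)C)cc2c(c1CC=C(C)C)O[C@H](c1ccccc1)CC2=O | intermediate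
18 | (2S)-7-hydroxy-6,8-bis(3-methylbut-2-enyl)-2-phenylchroman-4-one | CC(C)=CCc1cc2c(c(CC=C(C)C)c1O)O[C@H](c1ccccc1)CC2=O | target

## Step count and least certain steps

Total step count: 10. Longest linear sequence: 10 steps (from 1; 2 and 12 are bought).

**Step 8 (key step).**
- Most likely to go wrong: β-hydride elimination from an arylpalladium alkoxide followed by C–H reductive elimination, which means reductive loss of bromine together with oxidation of a carbinol. Oxidative addition may also be slow at the doubly flanked C8a–Br bond, and the C4 alkoxide may hold palladium in an unproductive five-membered chelate.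
- Fallback: ring C is closed at the other C–O bond (O1–C2) by SN2 displacement with inversion, so the mirror-image diol is needed. The detour sets out from 13 and comes back at 17.
  - Transfer hydrogenation as in step 7, but with RuCl[(R,R)-TsDPEN](p-cymene), should give the (1R,3R)-bromo diol F2 through the (3R)-hydroxy ketone F1.
  - Miyaura borylation (B2pin2, PdCl2(dppf), KOAc, dioxane, 90 °C) should give the arylboronic pinacol ester F3. This needs only oxidative addition and transmetalation under a weak base that forms no alkoxide.
  - Oxidation with NaBO3·4H2O in THF/H2O should give the (1R,3R)-phenol diol F4.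
  - Mitsunobu cyclisation (PPh3, DIAD, THF, 0 °C) lets the C8a phenoxide displace the activated C2 carbinol with inversion, giving the (2S,4R)-chromanol F5. The C4 hydroxyl has no ring-forming outlet.
  - MnO2 as in step 9 then gives 17.

**Step 2 (the same chemistry recurs in step 4).**
- Most likely to go wrong: ionisation of the tertiary allyl aryl ether, because the para-acylphenoxide is a good leaving group. The five-carbon unit is then lost by elimination instead of undergoing the [3,3] shift. Acid-promoted closure of the new ortho-prenylphenol during heating is a lesser risk.
- Fallback: the chain is put on as a robust primary allyl group and extended afterwards. The detour sets out from 1 and comes back at 6.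
  - O-allylation (allyl bromide, K2CO3, acetone) gives the allyl ether F6.
  - Thermal Claisen rearrangement (PhNEt2, 200 °C) passes through the allyl dienone F7 to the ortho-allylphenol F8.
  - Olefin cross-metathesis with 2-methylbut-2-ene (second-generation Grubbs catalyst RuCl2(H2IMes)(PCy3)(=CHPh), CH2Cl2, 40 °C) converts the allyl into the prenyl group and gives 6.

**Step 7.**
- Most likely to go wrong: stalling of the second reduction at the ortho-bromoaryl carbonyl, weaker stereocontrol at that hindered carbonyl, or partial loss of the acetal in the formic acid medium. Selectivity at the hindered carbonyl does not affect the configuration of 18.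
- Fallback: the reduction is stopped at 14, which is isolated. Its free hydroxyl then directs an Evans–Saksena reduction (Me4NBH(OAc)3, MeCN/AcOH, −20 °C). Hydride is delivered within the alkoxyborohydride, which gives the anti-diol 15, so substrate control replaces catalyst control at the second carbonyl. The detour sets out from 14 and comes back at 15, and it makes no compound outside the list (F0).

**Step 10.**
- Most likely to go wrong: protonation of a prenyl alkene and capture of the cation by the freed C7 phenol, or acid-promoted opening and reclosure of ring C with erosion at C2.
- Fallback: the acetal is exchanged without Brønsted acid. The detour sets out from 17 and comes back at 18. TMSOTf and 2,2'-bipyridyl (CH2Cl2, 0 °C) should convert the aryl MOM ether into the trimethylsilyl ether F9, which water hydrolyses at neutral pH to 18.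

## Further compounds

F1 | step 8 | (3R)-1-[2-bromo-4-(methoxymethoxy)-3,5-bis(3-methylbut-2-enyl)phenyl]-3-hydroxy-3-phenylpropan-1-one | O[C@@H](c1ccccc1)CC(=O)c1cc(CC=C(C)C)c(OCOC)c(CC=C(C)C)c1Br
F2 | step 8 | (1R,3R)-1-[2-bromo-4-(methoxymethoxy)-3,5-bis(3-methylbut-2-enyl)phenyl]-3-phenylpropane-1,3-diol | O[C@@H](c1ccccc1)C[C@@H](O)c1cc(CC=C(C)C)c(OCOC)c(CC=C(C)C)c1Br
F3 | step 8 | (1R,3R)-1-[4-(methoxymethoxy)-3,5-bis(3-methylbut-2-enyl)-2-(4,4,5,5-tetramethyl-1,3,2-dioxaborolan-2-yl)phenyl]-3-phenylpropane-1,3-diol | O[C@@H](c1ccccc1)C[C@@H](O)c1cc(CC=C(C)C)c(OCOC)c(CC=C(C)C)c1B2OC(C)(C)C(C)(C)O2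
F4 | step 8 | (1R,3R)-1-[2-hydroxy-4-(methoxymethoxy)-3,5-bis(3-methylbut-2-enyl)phenyl]-3-phenylpropane-1,3-diol | O[C@@H](c1ccccc1)C[C@@H](O)c1cc(CC=C(C)C)c(OCOC)c(CC=C(C)C)c1O
F5 | step 8 | (2S,4R)-7-(methoxymethoxy)-6,8-bis(3-methylbut-2-enyl)-2-phenylchroman-4-ol | COCOc1c(CC=C(C)C)cc2c(c1CC=C(C)C)O[C@H](c1ccccc1)C[C@H]2O
F6 | step 2 | 1-[2-bromo-4-(prop-2-enyloxy)phenyl]ethanone | CC(=O)c1ccc(OCC=C)cc1Br
F7 | step 2 | 4-acetyl-5-bromo-6-(prop-2-enyl)cyclohexa-2,4-dien-1-one | CC(=O)C1=C(Br)C(CC=C)C(=O)C=C1
F8 | step 2 | 1-[2-bromo-4-hydroxy-3-(prop-2-enyl)phenyl]ethanone | CC(=O)c1ccc(O)c(CC=C)c1Br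
F0 | step 7 | none | none
F9 | step 10 | (2S)-6,8-bis(3-methylbut-2-enyl)-2-phenyl-7-(trimethylsilyloxy)chroman-4-one | C[Si](C)(C)Oc1c(CC=C(C)C)cc2c(c1CC=C(C)C)O[C@H](c1ccccc1)CC2=O
A1 | alternative 1 | 7-(tert-butyldimethylsilyloxy)-4-methylene-6,8-bis(3-methylbut-2-enyl)-2-phenyl-4H-1,3-benzodioxine (racemic) | C=C1OC(c2ccccc2)Oc2c1cc(CC=C(C)C)c(O[Si](C)(C)C(C)(C)C)c2CC=C(C)C
A2 | alternative 1 | (2S)-7-(tert-butyldimethylsilyloxy)-6,8-bis(3-methylbut-2-enyl)-2-phenylchroman-4-one | CC(C)(C)[Si](C)(C)Oc1c(CC=C(C)C)cc2c(c1CC=C(C)C)O[C@H](c1ccccc1)CC2=O
A3 | alternative 2 | 2,10-dimethylundeca-2,9-dien-6-one | CC(C)=CCCC(=O)CCC=C(C)C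
A4 | alternative 2 | diethyl ethoxymethylenemalonate | CCOC=C(C(=O)OCC)C(=O)OCC
A5 | alternative 2 | ethyl 2,4-dihydroxy-3,5-bis(3-methylbut-2-enyl)benzoate | CCOC(=O)c1cc(CC=C(C)C)c(O)c(CC=C(C)C)c1O
A6 | alternative 3 | 6-iodo-2,4-bis(3-methylbut-2-enyl)benzene-1,3-diol | Oc1c(I)cc(CC=C(C)C)c(O)c1CC=C(C)C
A7 | alternative 3 | carbon monoxide | [C-]#[O+]
A8 | alternative 3 | phenylacetylene | C#Cc1ccccc1
A9 | alternative 3 | 7-hydroxy-6,8-bis(3-methylbut-2-enyl)-2-phenylchromen-4-one | CC(C)=CCc1cc2c(=O)cc(-c3ccccc3)oc2c(CC=C(C)C)c1O
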